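Its constants are those of an exercise; the run is a simulation.

I read every flask at 2.0 min, so I follow one molecule of starting material up to that moment and ask its chances at each fork.

common to all: gas 0.64 mM (held); time 2.0 min

| run | starting material | second substrate | remark |
|---|---|---|---|
| spring | 0.013 M (fed, over 80 s) | 2.00 equiv | all else is in the flask from the start; the feed brings no volume worth counting |
| midnight | 0.013 M | 2.00 equiv | everything together at the start |
| dusk | 0.013 M | 2.00 equiv (fed, over 80 s) | all else is in the flask from the start; the feed brings no volume worth counting |
| winter | 0.013 M (fed, over 8.0 s) | 2.00 equiv | all else is in the flask from the start; the feed brings no volume worth counting |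
| summer | 0.013 M | 2.00 equiv (in portions, 5, over 80 s) | first portion at the start, last at 80 s |

1. which flask leads in amount of target, in percent of the starting material charged ("all alike" within 1.5 percentage points) (spring / midnight / dusk / winter / summer / all alike)
2. how much target is there at the end, in percent of the starting material charged: spring
3. how much target is there at the end, in percent of the starting material charged: midnight
4. how much target is there at the end, in percent of the starting material charged: dusk
5. how much target is there at the end, in percent of the starting material charged: winter
6. how much target is there at the end, in percent of the starting material charged: summer

- at the start none of reagent is dissolved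
- run time (spring): 2.0 min

    starting material + reagent → target (k1 = 59.7 /M/s)
    second substrate + reagent → second product (k2 = 1.15 /M/s)
    starting material + second substrate → cross product (k3 = 0.0544 /M/s)
    target → over-reaction product A (k4 = 1.81 × 10⁻⁵ /s)
    gas ⇌ reagent, rate k5*(csat - [reagent]) (k5 = 6.93 /s, csat = 0.64 mM)
    target → over-reaction product B (k6 = 0.0105 /s)

Taking [reagent] at its saturation value 0.64 mM and second substrate as charged, I let starting material go to target at a pseudo-first-order rate of 0.0382 /s and to cross product at 0.00141 /s, which is slower. In midnight, the early demand slows the first rate by a factor of about 0.899, which I set aside. Over-reaction product A forms more slowly than B, so I count target as lost at 0.0105 /s. The two forks of starting material add up to a combined loss rate of 0.0396 /s.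

My carried quantity is the lead factor, the number by which a late reading of target exceeds what a charge born entirely as target at the start would leave:

H = 1.31

By the reading, decay leaves a share 0.284 and unconverted starting material a share 0.00861. A steady feed multiplies each share by the average, over the feed, of the exponential growth at that term's rate.

midnight: 1.31 × (0.284 − 0.00861) = 36.1%

spring: 1.31 × (1.57 × 0.284 − 7.19 × 0.00861) = 50.2%

winter: 1.31 × (1.04 × 0.284 − 1.18 × 0.00861) = 37.5%

With the cross step struck out, midnight's line gives 37.7%, and I put dusk and summer between that and 36.1%. So I expect spring to hold more target than the others.

The forecast names spring, with 50% there, 37.3% in midnight, 38.4% in dusk, 39% in winter and 38.3% in summer, on the ground that “the end amount therefore depends mostly on how late the target is formed”. Its numbers for midnight and winter are higher than my lines.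

The simulation puts spring first, with 50.2%; midnight holds 36.6%, dusk 37.6%, winter 37.9% and summer 37.6%.

Against those results, my lines gave 50.2% for spring and 36.1% for midnight. The neighbouring flask is midnight read at 8.0 min, where starting material stands at 0%, so the second term of the line drops out and the lead factor 1.31 times the decay share 0.00647 gives 0.848%. That flask holds 0.859% target.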